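## The problem

The target, 1-(7-hydroxy-5-methoxy-2,2-dimethyl-2H-chromen-6-yl)-2-(4-methoxyphenyl)ethan-1-one (21), is a deoxybenzoin whose aryl half is a phloroglucinol ring (ring A) fused through C4a and C8a to a 2,2-dimethyl-2H-pyran (ring B). All six carbons of ring A are different: C4a carries the vinyl carbon C4, C5 a methoxy group, C6 the arylacetyl group, C7 a free hydroxyl, C8 a hydrogen and C8a the pyran oxygen O1. The problem is therefore regiochemical: the three ring oxygens must be told apart, and the acyl group must go to C6 and not to C8, which is also flanked by two oxygens. There is no stereocenter (C2 is a gem-dimethyl carbon), so nothing has to be set or relayed. The fragile parts are the electron-rich C3=C4 double bond (strong acid, electrophiles, hydrogenation), the enolisable ArCO–CH2–Ar' unit and the C7 phenol, which must be masked whenever an aryne or an organometallic is present. The key step is possible because O1 and C4 sit on adjacent benzene carbons with the C5 methoxy group directly beside C4a. This is the pattern left when the oxygen and carbon of an aldehyde C=O add across a 3-methoxy aryne, the methoxy group sending oxygen to the far carbon. C6 is not adjacent to that triple bond, so a substituent placed there can pass through the aryne step untouched.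

## Retrosynthesis

**21 from 20.** The O–CH2 bond of a methoxymethyl (MOM) ether at C7 is cut last. The phenol cannot be free during the aryne or organometallic steps, and a MOM ether ortho to a ketone is removed by dilute acid that the acyl-deactivated chromene should tolerate. Precursor 20 differs from 21 only by this acetal.

**20 from 16 and 17.** The C6–C(=O) bond is cut to a C6 bromide (16) and 4-methoxyphenylacetyl chloride (17). Direct deprotonation of a bromine-free chromene was considered and set aside: C6 and C8 both lie between two oxygens, and the in-plane lone pair of O1 points at C8, so the site of metalation cannot be predicted. Bromine–lithium exchange is regiospecific. Cutting the C(=O)–CH2 bond instead would cost an extra oxidation step and is kept as a fallback. The forward step needs an aryl metal that acylates without deprotonating the acidic CH2 of 17, hence transmetalation to zinc.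

**16 from 11 and 12 (key disconnection).** Three bonds of ring B are cut at once (C8a–O1, C4a–C4 and O1–C2), leading to ortho-silylaryl triflate 11 and 3-methylbut-2-enal (12) via aryne 13, benzoxete 14 and ortho-quinone methide 15. A classical chromenylation of a phenol with 12 would need a free hydroxyl at C8a and would have to choose between two ortho carbons. Here both new ring bonds form at the two carbons of the triple bond, and the methoxy group decides which receives oxygen. The precursor is monocyclic and five carbons smaller. The forward reaction must have carbonyl addition outrun the ene reaction and the capture of 15 by a second aryne.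

**11 from 10 from 9.** The S–O bond of the triflate and then the O–Si bond of a tert-butyldimethylsilyl ether are cut. The phenol oxygen must be masked during the metalation that makes 9. A silyl ether was chosen because it does not coordinate lithium and so cannot draw the base toward the neighbouring SiMe3 group.

**9 from 7.** The C–Br bond is cut. In 7 the future C6 is the only C–H flanked by two coordinating oxygens (OMe and OMOM). The future C8 has one director and stands next to the bulky SiMe3 group. The C6/C8 question is therefore settled here, before O1 exists, and not on the chromene.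

**7 from 6 from 2.** The MOM ether is cut to phenol 6, which goes back to hydroquinone 2 through bis-silyl ether 3, phenoxide 4 and mixed silyl ether 5. The C–Si bond comes from a retro-Brook shift. Only the oxygen next to bromine can pass its silicon to carbon, so the two hydroxyls of 2 are told apart by the position of the bromine, not by a selective protection.

**2 from 1.** The aryl–CHO bond is cut (Dakin oxidation). Commercial 5-bromovanillin (1) already has OMe, OH and Br on three neighbouring carbons, and its formyl group, para to the hydroxyl, marks where the fourth oxygen is needed.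

## Roads not taken

**Alternative 1:** The C6–C(=O) bond and the C5–O bond are cut together.
- Precursors: the aryne from silyl triflate A1, 2-(methoxymethoxy)-4-[(2-methylbut-3-yn-2-yl)oxy]-6-(trimethylsilyl)phenyl trifluoromethanesulfonate, and 4-methoxyphenylacetic acid (A2).
- Forward key step: fluoride frees the aryne, the carboxylate oxygen adds to the carbon remote from the MOM ether, the aryl anion attacks the new ester carbonyl, and the four-membered intermediate opens to ortho-hydroxyaryl ketone A3, 1-[2-hydroxy-6-(methoxymethoxy)-4-[(2-methylbut-3-yn-2-yl)oxy]phenyl]-2-(4-methoxyphenyl)ethanone.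
- Merits: the acyl group and its neighbouring oxygen arrive in one step with their ortho relationship fixed by mechanism. The acid is used as such and no organometallic acylation is needed. In this respect the road is better than the chosen one, which spends steps 4, 5 and 8 on a bromine handle and its use.
- Weak points: the O–H of A2 can protonate the aryl anion before acyl transfer, giving an aryl ester. The benzylic CH2 is acidic and the alkyne is a possible aryne trap. No ring closes, so ring B must still be made by thermal rearrangement of the aryl propargyl ether, which can choose between two free ortho carbons. Only closure beside the new hydroxyl leads on, and it must be followed by methylation of that chelated hydroxyl and MOM removal. A1 needs about as many steps as 11.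
- Comparison: total length is similar. The chosen plan offers a pyran ring whose two points of attachment are fixed by the aryne, against the more direct acyl introduction of this road.

**Alternative 2:** Ring A itself is cut between the acyl-bearing carbon and a neighbouring C–O carbon.
- Precursor: the open-chain triketo ester A4, methyl 8-(4-methoxyphenyl)-3,5,7-trioxooctanoate.
- Forward key step: with Mg(OMe)2 the methylene between two ketones attacks the ester carbonyl (Claisen condensation), and enolisation gives acylphloroglucinol A5, 2-(4-methoxyphenyl)-1-(2,4,6-trihydroxyphenyl)ethanone.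
- Merits: biomimetic; the ring and the acyl group form in one step from non-aromatic material. The front end is very short, since A5 is also within reach by a single Hoesch acylation of the commercial triphenol. On step count this road clearly beats the chosen one.
- Weak points: A4 is a labile poly-β-carbonyl compound with a competing aldol mode (terminal methylene onto the far ketone, giving a resorcylate) and pyrone formation. A5 has three hydroxyls, two of them equivalent. Ring B must then be added with 12 through the para hydroxyl and not an ortho one. After that, only the hydroxyl next to C4a may be methylated, in the presence of a second hydroxyl equally chelated to the ketone.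
- Comparison: neither selection is controlled by structure, so the short sequence would pay with isomer separations in its last two steps. The chosen plan is about twice as long but differentiates the three oxygens from compound 2 onward.

**Alternative 3:** Both bonds to the carbonyl carbon are cut.
- Precursors: aryl iodide A6, 2-iodo-1,3,5-tris(methoxymethoxy)benzene; carbon monoxide (A7); and (4-methoxybenzyl)zinc chloride (A8).
- Forward key step: carbonylative Negishi coupling. A6 adds oxidatively to zerovalent palladium (Pd(PPh3)4), A7 inserts, A8 transmetalates, and reductive elimination gives ketone A9, 2-(4-methoxyphenyl)-1-[2,4,6-tris(methoxymethoxy)phenyl]ethanone.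
- Merits: convergent and neutral. The symmetric A6 raises no regiochemical question, and no enolisable acid chloride is used. In convergence and mildness the ketone-forming step is at least as good as step 8 of the chosen route.
- Weak points: the aryl–palladium intermediate is flanked by two ortho ethers and is electron-rich, so insertion of A7 is slow and direct coupling to the diarylmethane competes, as does homocoupling of A8. The symmetry that makes A6 easy must later be broken: deprotection of A9 gives A5 and with it the two unselective steps of alternative 2.
- Comparison: the chosen plan offers pre-differentiated oxygens and a regiospecific C6 handle against the better ketone construction of this road.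

Key step: step 7

Remark: compounds 1, 12 and 17 are taken as purchased; 21 has no stereocenter, so the route carries no stereochemical element apart from the transient alkene geometry of 15.

## Route

Step 1
Reactants: 1 5-bromovanillin (3-bromo-4-hydroxy-5-methoxybenzaldehyde)
Product: 2 2-bromo-6-methoxybenzene-1,4-diol
Conditions: H2O2 (30% aq), NaOH (aq), N2, 0 °C → rt; then HCl
Reagents that add atoms: hydrogen peroxide, OO
Why: Dakin oxidation: the hydroperoxide anion adds to the aldehyde, the aryl group bearing a para oxido substituent migrates to oxygen and the aryl formate is hydrolysed in the basic medium. Exclusion of air and an acidic work-up should keep the hydroquinone from oxidising to the quinone.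

Step 2
Reactants: 2 2-bromo-6-methoxybenzene-1,4-diol
Product: 6 4-[(tert-butyldimethylsilyl)oxy]-3-methoxy-5-(trimethylsilyl)phenol, via bis(trimethylsilyl) ether 3 (not isolated), via lithium phenoxide 4 (not isolated), via mixed silyl ether 5 (not isolated)
Conditions: HMDS, THF, reflux, then evaporation; n-BuLi, THF, −78 °C → rt; TBSOTf, −78 → 0 °C; citric acid, MeOH, rt
Reagents that add atoms: hexamethyldisilazane, C[Si](C)(C)N[Si](C)(C)C; tert-butyldimethylsilyl trifluoromethanesulfonate, CC(C)(C)[Si](C)(C)OS(=O)(=O)C(F)(F)F
Why: Both hydroxyls are silylated, then bromine–lithium exchange triggers a 1,3 O→C silyl shift (retro-Brook rearrangement) that only the oxygen ortho to the lithiated carbon can undergo, so phenoxide 4 forms at one oxygen alone. TBSOTf caps that phenoxide, and the remaining unhindered aryl O–SiMe3 ether is the only silyl ether cleaved by mild acidic methanolysis.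

Step 3
Reactants: 6 4-[(tert-butyldimethylsilyl)oxy]-3-methoxy-5-(trimethylsilyl)phenol
Product: 7 tert-butyl[2-methoxy-4-(methoxymethoxy)-6-(trimethylsilyl)phenoxy]dimethylsilane
Conditions: MOMCl, i-Pr2NEt, CH2Cl2, 0 °C → rt
Reagents that add atoms: chloromethyl methyl ether, COCCl
Why: O-Alkylation of an unhindered phenol with a reactive α-chloro ether under amine base; the aryl silyl ether and the arylsilane are inert to these conditions.

Step 4
Reactants: 7 tert-butyl[2-methoxy-4-(methoxymethoxy)-6-(trimethylsilyl)phenoxy]dimethylsilane
Product: 9 [3-bromo-2-methoxy-4-(methoxymethoxy)-6-(trimethylsilyl)phenoxy](tert-butyl)dimethylsilane, via aryllithium 8 (not isolated)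
Conditions: s-BuLi, TMEDA, THF, −78 °C; BrCl2CCCl2Br, −78 °C → rt
Reagents that add atoms: 1,2-dibromo-1,1,2,2-tetrachloroethane, ClC(Cl)(Br)C(Cl)(Cl)Br
Why: Directed ortho-metalation removes the only ring hydrogen flanked by two coordinating oxygens (OMe and OMOM); the other ring hydrogen has a single director and sits beside the SiMe3 group, and the silyl ether does not direct. The aryllithium is brominated by halogen transfer from the polyhaloethane.

Step 5
Reactants: 9 [3-bromo-2-methoxy-4-(methoxymethoxy)-6-(trimethylsilyl)phenoxy](tert-butyl)dimethylsilane
Product: 10 3-bromo-2-methoxy-4-(methoxymethoxy)-6-(trimethylsilyl)phenol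
Conditions: TBAF, AcOH, THF, 0 °C
Reagents that add atoms: none
Why: Fluoride cleaves the aryl O–Si bond, which has a phenoxide leaving group, far faster than the unactivated aryl C–SiMe3 bond; acetic acid buffers the phenoxide.

Step 6
Reactants: 10 3-bromo-2-methoxy-4-(methoxymethoxy)-6-(trimethylsilyl)phenol
Product: 11 3-bromo-2-methoxy-4-(methoxymethoxy)-6-(trimethylsilyl)phenyl trifluoromethanesulfonate
Conditions: Tf2O, pyridine, CH2Cl2, 0 °C
Reagents that add atoms: trifluoromethanesulfonic anhydride, O=S(=O)(OS(=O)(=O)C(F)(F)F)C(F)(F)F
Why: O-Sulfonylation of the phenol, the standard closing step in the preparation of ortho-silylaryl triflates; the MOM ether, aryl bromide and arylsilane are unaffected.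

Step 7
Reactants: 11 3-bromo-2-methoxy-4-(methoxymethoxy)-6-(trimethylsilyl)phenyl trifluoromethanesulfonate; 12 3-methylbut-2-enal
Product: 16 6-bromo-5-methoxy-7-(methoxymethoxy)-2,2-dimethyl-2H-chromene, via aryne 13 (not isolated), via benzoxete 14 (not isolated), via ortho-quinone methide 15 (not isolated)
Conditions: CsF, 12 (excess), MeCN, rt, slow addition of 11
Reagents that add atoms: none
Why: Fluoride attacks the silicon of 11 and triflate leaves, releasing aryne 13. The carbonyl oxygen of 12 adds to the aryne carbon remote from the methoxy group, and the aryl anion so formed beside OMe closes onto the carbonyl carbon, a formal [2+2] addition that gives benzoxete 14. Thermal 4π electrocyclic opening of 14 gives ortho-quinone methide 15, a 1-oxatriene, whose thermal disrotatory oxa-6π electrocyclisation forms O1–C2 and closes ring B with rearomatisation. The closest known reaction type is the insertion of arynes into the C=O bond of α,β-unsaturated aldehydes to give 2H-chromenes. No stereocenter is formed, since C2 carries two methyl groups. The step needs oxygen to add at the future C8a; the methoxy group next to the triple bond secures this by polarising the aryne, and the bromine meta to the anionic carbon reinforces it. It also needs carbonyl addition to outrun the ene reaction with the allylic methyl groups and the capture of 15 by a second aryne; the electron-poor alkene of 12 is a poor ene partner, and slow release of 13 into excess 12 keeps the aryne concentration low. The aryl bromide is not adjacent to the triple bond and is a spectator under fluoride.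

Step 8
Reactants: 16 6-bromo-5-methoxy-7-(methoxymethoxy)-2,2-dimethyl-2H-chromene; 17 4-methoxyphenylacetyl chloride
Product: 20 1-[5-methoxy-7-(methoxymethoxy)-2,2-dimethyl-2H-chromen-6-yl]-2-(4-methoxyphenyl)ethan-1-one, via aryllithium 18 (not isolated), via arylzinc chloride 19 (not isolated)
Conditions: n-BuLi, THF, −78 °C; ZnCl2, −78 → 0 °C; 17, Pd(PPh3)4 (cat.), THF, 0 °C → rt
Reagents that add atoms: none
Why: Bromine–lithium exchange is much faster than any ring deprotonation and fixes the metal at C6. Transmetalation to zinc gives a nucleophile too weakly basic to deprotonate 17, and the Pd(PPh3)4-catalysed Negishi acylation forms the ketone without over-addition.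

Step 9
Reactants: 20 1-[5-methoxy-7-(methoxymethoxy)-2,2-dimethyl-2H-chromen-6-yl]-2-(4-methoxyphenyl)ethan-1-one
Product: 21 1-(7-hydroxy-5-methoxy-2,2-dimethyl-2H-chromen-6-yl)-2-(4-methoxyphenyl)ethan-1-one
Conditions: HCl (3 M aq), MeOH, 40 °C
Reagents that add atoms: none
Why: Acid-catalysed acetal methanolysis; a MOM ether ortho to a ketone is cleaved under mild conditions and the freed phenol is held by a hydrogen bond to the carbonyl. The chromene double bond, deactivated by the acyl group, should tolerate dilute acid.

## Compound list

1 | 5-bromovanillin (3-bromo-4-hydroxy-5-methoxybenzaldehyde) | COc1cc(C=O)cc(Br)c1O | starting material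
2 | 2-bromo-6-methoxybenzene-1,4-diol | COc1cc(O)cc(Br)c1O | intermediate
3 | 1-bromo-3-methoxy-2,5-bis[(trimethylsilyl)oxy]benzene | COc1cc(O[Si](C)(C)C)cc(Br)c1O[Si](C)(C)C | intermediate
4 | lithium 2-methoxy-6-(trimethylsilyl)-4-[(trimethylsilyl)oxy]phenolate | COc1cc(O[Si](C)(C)C)cc([Si](C)(C)C)c1[O-].[Li+] | intermediate
5 | tert-butyl{2-methoxy-6-(trimethylsilyl)-4-[(trimethylsilyl)oxy]phenoxy}dimethylsilane | COc1cc(O[Si](C)(C)C)cc([Si](C)(C)C)c1O[Si](C)(C)C(C)(C)C | intermediate
6 | 4-[(tert-butyldimethylsilyl)oxy]-3-methoxy-5-(trimethylsilyl)phenol | COc1cc(O)cc([Si](C)(C)C)c1O[Si](C)(C)C(C)(C)C | intermediate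
7 | tert-butyl[2-methoxy-4-(methoxymethoxy)-6-(trimethylsilyl)phenoxy]dimethylsilane | COCOc1cc([Si](C)(C)C)c(O[Si](C)(C)C(C)(C)C)c(OC)c1 | intermediate
8 | {3-[(tert-butyldimethylsilyl)oxy]-2-methoxy-6-(methoxymethoxy)-4-(trimethylsilyl)phenyl}lithium | COCOc1cc([Si](C)(C)C)c(O[Si](C)(C)C(C)(C)C)c(OC)c1[Li] | intermediate
9 | [3-bromo-2-methoxy-4-(methoxymethoxy)-6-(trimethylsilyl)phenoxy](tert-butyl)dimethylsilane | COCOc1cc([Si](C)(C)C)c(O[Si](C)(C)C(C)(C)C)c(OC)c1Br | intermediate
10 | 3-bromo-2-methoxy-4-(methoxymethoxy)-6-(trimethylsilyl)phenol | COCOc1cc([Si](C)(C)C)c(O)c(OC)c1Br | intermediate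
11 | 3-bromo-2-methoxy-4-(methoxymethoxy)-6-(trimethylsilyl)phenyl trifluoromethanesulfonate | COCOc1cc([Si](C)(C)C)c(OS(=O)(=O)C(F)(F)F)c(OC)c1Br | intermediate
12 | 3-methylbut-2-enal | CC(C)=CC=O | starting material
13 | 4-bromo-3-methoxy-5-(methoxymethoxy)-1,2-didehydrobenzene | COC1=C(Br)C(OCOC)=CC#C1 | intermediate
14 | 4-bromo-3-methoxy-5-(methoxymethoxy)-2-(2-methylprop-1-en-1-yl)-2H-benzo[b]oxete (racemic) | COCOc1cc2OC(C=C(C)C)c2c(OC)c1Br | intermediate
15 | (6Z)-4-bromo-5-methoxy-3-(methoxymethoxy)-6-(3-methylbut-2-en-1-ylidene)cyclohexa-2,4-dien-1-one | O=C1C=C(OCOC)C(Br)=C(OC)/C1=C/C=C(C)C | intermediate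
16 | 6-bromo-5-methoxy-7-(methoxymethoxy)-2,2-dimethyl-2H-chromene | COCOc1cc2OC(C)(C)C=Cc2c(OC)c1Br | intermediate
17 | 4-methoxyphenylacetyl chloride | COc1ccc(CC(=O)Cl)cc1 | starting material
18 | [5-methoxy-7-(methoxymethoxy)-2,2-dimethyl-2H-chromen-6-yl]lithium | COCOc1cc2OC(C)(C)C=Cc2c(OC)c1[Li] | intermediate
19 | chloro[5-methoxy-7-(methoxymethoxy)-2,2-dimethyl-2H-chromen-6-yl]zinc | COCOc1cc2OC(C)(C)C=Cc2c(OC)c1[Zn]Cl | intermediate
20 | 1-[5-methoxy-7-(methoxymethoxy)-2,2-dimethyl-2H-chromen-6-yl]-2-(4-methoxyphenyl)ethan-1-one | COCOc1cc2OC(C)(C)C=Cc2c(OC)c1C(=O)Cc1ccc(OC)cc1 | intermediate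
21 | 1-(7-hydroxy-5-methoxy-2,2-dimethyl-2H-chromen-6-yl)-2-(4-methoxyphenyl)ethan-1-one | COc1ccc(CC(=O)c2c(O)cc3c(c2OC)C=CC(C)(C)O3)cc1 | target

## Step count and least certain steps

Total step count: 9. Longest linear sequence: 9 steps (1 to 21); 12 and 17 enter as purchased compounds.

**Step 7 (key step).** The aryne may be consumed by the ene reaction with the allylic methyl groups, the aryl anion may be protonated before ring closure, 15 may be trapped by a second aryne, or fluoride may cause self-condensation of the enal. All of these would divert material before the oxa-6π closure. Fallback: starting from 11, the aryne would be released with CsF in DMF, whose C=O bond inserts in the same regiochemical sense. Aqueous work-up would give 3-bromo-6-hydroxy-2-methoxy-4-(methoxymethoxy)benzaldehyde F1. Addition of 2-methylprop-1-enylmagnesium bromide (excess, THF, 0 °C) would give racemic 4-bromo-2-(1-hydroxy-3-methylbut-2-en-1-yl)-3-methoxy-5-(methoxymethoxy)phenol F2. Mild dehydration (PPTS, toluene, warm) should pass through the same intermediate 15 and the same electrocyclisation. The fallback rejoins the route at 16.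

**Step 2.** During the warm-up needed for the silyl shift, silyl groups may exchange between phenoxide 4 and the aryl silyl ether of another molecule, or capping of the hindered phenoxide may be incomplete. Either would blur the differentiation of the two oxygens. Fallback: starting from 2, the less hindered hydroxyl would be protected first (MOMCl, i-Pr2NEt, CH2Cl2, low temperature) to give 2-bromo-6-methoxy-4-(methoxymethoxy)phenol F3. Silylation with HMDS would give [2-bromo-6-methoxy-4-(methoxymethoxy)phenoxy]trimethylsilane F4. Bromine–lithium exchange with retro-Brook shift, then TBSOTf, would follow. Here the oxygens are told apart by steric hindrance, not by the silyl shift. The fallback rejoins the route at 7.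

**Step 4.** Metalation may occur beside the SiMe3 group, the base may attack the silyl ether, or halogen transfer may be incomplete, so that bromine is not placed cleanly at the future C6. Fallback: starting from 7, the handle would be given up and C8 blocked after ring B is built.
- TBAF/AcOH would give 2-methoxy-4-(methoxymethoxy)-6-(trimethylsilyl)phenol F5.
- Tf2O/pyridine would give 2-methoxy-4-(methoxymethoxy)-6-(trimethylsilyl)phenyl trifluoromethanesulfonate F6.
- CsF and 12 would give 5-methoxy-7-(methoxymethoxy)-2,2-dimethyl-2H-chromene F7.
- n-BuLi then TMSCl is expected to silylate C8, where O1 and the MOM ether cooperate, giving [5-methoxy-7-(methoxymethoxy)-2,2-dimethyl-2H-chromen-8-yl]trimethylsilane F8.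
- s-BuLi/TMEDA, ZnCl2, then 17 with Pd(PPh3)4 would acylate the remaining position to give 1-[5-methoxy-7-(methoxymethoxy)-2,2-dimethyl-8-(trimethylsilyl)-2H-chromen-6-yl]-2-(4-methoxyphenyl)ethan-1-one F9.
- HCl in MeOH should remove both the MOM group and the C8 silyl group (protodesilylation of the activated position).

The fallback rejoins the route at 21.

**Step 8.** The hindered, di-ortho-substituted arylzinc may transmetalate slowly to palladium, leaving time for decarbonylation of the acyl-palladium species or ketene formation from 17. Adventitious protonation of 18 would give simple debromination. Fallback: starting from 16, the ketone would be built from the other side.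
- Bromine–lithium exchange and quenching with DMF would give 5-methoxy-7-(methoxymethoxy)-2,2-dimethyl-2H-chromene-6-carbaldehyde F10.
- 4-Methoxybenzylmagnesium chloride would add to give racemic 1-[5-methoxy-7-(methoxymethoxy)-2,2-dimethyl-2H-chromen-6-yl]-2-(4-methoxyphenyl)ethan-1-ol F11.
- Dess–Martin oxidation would give the ketone.

The fallback rejoins the route at 20.

## Further compounds

F1 | step 7 | 3-bromo-6-hydroxy-2-methoxy-4-(methoxymethoxy)benzaldehyde | COc1c(Br)c(OCOC)cc(O)c1C=O
F2 | step 7 | 4-bromo-2-(1-hydroxy-3-methylbut-2-en-1-yl)-3-methoxy-5-(methoxymethoxy)phenol (racemic) | COc1c(Br)c(OCOC)cc(O)c1C(O)C=C(C)C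
F3 | step 2 | 2-bromo-6-methoxy-4-(methoxymethoxy)phenol | COc1cc(OCOC)cc(Br)c1O
F4 | step 2 | [2-bromo-6-methoxy-4-(methoxymethoxy)phenoxy]trimethylsilane | COc1cc(OCOC)cc(Br)c1O[Si](C)(C)C
F5 | step 4 | 2-methoxy-4-(methoxymethoxy)-6-(trimethylsilyl)phenol | COc1cc(OCOC)cc([Si](C)(C)C)c1O
F6 | step 4 | 2-methoxy-4-(methoxymethoxy)-6-(trimethylsilyl)phenyl trifluoromethanesulfonate | COc1cc(OCOC)cc([Si](C)(C)C)c1OS(=O)(=O)C(F)(F)F
F7 | step 4 | 5-methoxy-7-(methoxymethoxy)-2,2-dimethyl-2H-chromene | COCOc1cc(OC)c2C=CC(C)(C)Oc2c1
F8 | step 4 | [5-methoxy-7-(methoxymethoxy)-2,2-dimethyl-2H-chromen-8-yl]trimethylsilane | COCOc1cc(OC)c2C=CC(C)(C)Oc2c1[Si](C)(C)C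
F9 | step 4 | 1-[5-methoxy-7-(methoxymethoxy)-2,2-dimethyl-8-(trimethylsilyl)-2H-chromen-6-yl]-2-(4-methoxyphenyl)ethan-1-one | COCOc1c(C(=O)Cc2ccc(OC)cc2)c(OC)c2C=CC(C)(C)Oc2c1[Si](C)(C)C
F10 | step 8 | 5-methoxy-7-(methoxymethoxy)-2,2-dimethyl-2H-chromene-6-carbaldehyde | COCOc1cc2OC(C)(C)C=Cc2c(OC)c1C=O
F11 | step 8 | 1-[5-methoxy-7-(methoxymethoxy)-2,2-dimethyl-2H-chromen-6-yl]-2-(4-methoxyphenyl)ethan-1-ol (racemic) | COCOc1cc2OC(C)(C)C=Cc2c(OC)c1C(O)Cc1ccc(OC)cc1
A1 | alternative 1 | 2-(methoxymethoxy)-4-[(2-methylbut-3-yn-2-yl)oxy]-6-(trimethylsilyl)phenyl trifluoromethanesulfonate | COCOc1cc(OC(C)(C)C#C)cc([Si](C)(C)C)c1OS(=O)(=O)C(F)(F)F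
A2 | alternative 1 | 4-methoxyphenylacetic acid | COc1ccc(CC(=O)O)cc1
A3 | alternative 1 | 1-[2-hydroxy-6-(methoxymethoxy)-4-[(2-methylbut-3-yn-2-yl)oxy]phenyl]-2-(4-methoxyphenyl)ethanone | COCOc1cc(OC(C)(C)C#C)cc(O)c1C(=O)Cc1ccc(OC)cc1
A4 | alternative 2 | methyl 8-(4-methoxyphenyl)-3,5,7-trioxooctanoate | COC(=O)CC(=O)CC(=O)CC(=O)Cc1ccc(OC)cc1
A5 | alternative 2 | 2-(4-methoxyphenyl)-1-(2,4,6-trihydroxyphenyl)ethanone | COc1ccc(CC(=O)c2c(O)cc(O)cc2O)cc1
A6 | alternative 3 | 2-iodo-1,3,5-tris(methoxymethoxy)benzene | COCOc1cc(OCOC)c(I)c(OCOC)c1
A7 | alternative 3 | carbon monoxide | [C-]#[O+]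
A8 | alternative 3 | (4-methoxybenzyl)zinc chloride | COc1ccc(C[Zn]Cl)cc1
A9 | alternative 3 | 2-(4-methoxyphenyl)-1-[2,4,6-tris(methoxymethoxy)phenyl]ethanone | COCOc1cc(OCOC)c(C(=O)Cc2ccc(OC)cc2)c(OCOC)c1
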